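**Plan**

- Retrosynthetic cuts, in order: the aryl C5'–side-chain bond (Heck, isoprene); the O1–C2 bond of ring C together with the four O-benzyl groups; the C3–C4 bond, by reversing a 1,2-aroyl shift to a chalcone epoxide; the epoxide C–O bonds; the Cα=Cβ bond of the chalcone (Claisen–Schmidt).
- Enabling feature: C3 of ring C is a branch point bonded to ring B, to the C4 carbonyl and to C2, a CH at the aldehyde oxidation level. This 2-aryl-3-oxopropanal pattern is what an aroyl shift onto the benzylic carbon of a linear chalcone epoxide delivers.
- Forward: the ring A ketone (tribenzylated phloroacetophenone) and the ring B aldehyde (O-benzyl-5-bromoisovanillin, from 5-bromovanillin by demethylation and regioselective 4-O-methylation) are joined to the linear C6–C3–C6 chain. The chain is epoxidised and branched by the acyl shift, ring C closes on debenzylation, and the diene is attached last because it would not survive the Lewis acids.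
- Stereochemistry: the target has no stereocentre. Its only stereo-element, the E double bond of the side chain, comes from syn insertion and syn β-hydride elimination in the Heck step. The trans epoxide is racemic and both its centres are erased in the key step.

Key step: step 7

Remark: the 2-aryl-3-oxopropanals of steps 7 and 8 are written as dicarbonyl tautomers although enol forms should dominate; their methine centre is configurationally labile and left undefined, and the epoxide is racemic with one enantiomer drawn.

**Step 1**
Reactants: 1 5-bromovanillin
Product: 2 3-bromo-4,5-dihydroxybenzaldehyde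
Conditions: AlCl3, pyridine, CH2Cl2, reflux; then aq. HCl
Reagents that add atoms: none
Why: Lewis-acid-assisted aryl methyl ether cleavage, in which AlCl3 chelates the ortho-hydroxy-methoxy pair and pyridine takes the activated methyl group by SN2 attack, a demethylation that is standard for vanillin-type aldehydes and leaves the aldehyde and the aryl bromide alone.

**Step 2**
Reactants: 2 3-bromo-4,5-dihydroxybenzaldehyde; 3 iodomethane
Product: 4 3-bromo-5-hydroxy-4-methoxybenzaldehyde
Conditions: MeI (1.1 equiv), Li2CO3, DMF, 40 °C
Reagents that add atoms: iodomethane, CI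
Why: Regioselective Williamson etherification, since the 4-OH (para to the formyl group, ortho to bromine) is the more acidic phenol, so the weak base Li2CO3 forms only its phenoxide and one equivalent of MeI methylates it while the 5-OH stays free.

**Step 3**
Reactants: 4 3-bromo-5-hydroxy-4-methoxybenzaldehyde; 5 benzyl bromide
Product: 6 3-(benzyloxy)-5-bromo-4-methoxybenzaldehyde
Conditions: BnBr, K2CO3, DMF, 60 °C
Reagents that add atoms: benzyl bromide, BrCc1ccccc1
Why: Williamson etherification of the one remaining phenol, with no competing site left.

**Step 4**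
Reactants: 7 2,4,6-trihydroxyacetophenone; 5 benzyl bromide
Product: 8 2,4,6-tris(benzyloxy)acetophenone
Conditions: BnBr (3.5 equiv), K2CO3, DMF, 80 °C
Reagents that add atoms: benzyl bromide, BrCc1ccccc1
Why: Threefold Williamson etherification, in which heating in DMF is needed for the two hydrogen-bonded ortho phenols and carbonate in a dipolar aprotic solvent favours O- over C-benzylation of the phloroglucinol ring.

**Step 5**
Reactants: 8 2,4,6-tris(benzyloxy)acetophenone; 6 3-(benzyloxy)-5-bromo-4-methoxybenzaldehyde
Product: 9 (E)-3-[3-(benzyloxy)-5-bromo-4-methoxyphenyl]-1-[2,4,6-tris(benzyloxy)phenyl]prop-2-en-1-one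
Conditions: KOH, EtOH/THF, rt
Reagents that add atoms: none
Why: Claisen–Schmidt condensation, in which the methyl ketone enolate adds to the non-enolisable aldehyde and E1cB loss of water gives the conjugated enone in its thermodynamically preferred E geometry.

**Step 6**
Reactants: 9 (E)-chalcone
Product: 10 racemic trans-[3-(3-benzyloxy-5-bromo-4-methoxyphenyl)oxiran-2-yl][2,4,6-tris(benzyloxy)phenyl]methanone, (2S*,3R*)
Conditions: 30% aq. H2O2, NaOH, MeOH/THF, 0 °C to rt
Reagents that add atoms: hydrogen peroxide, OO
Why: Weitz–Scheffer nucleophilic epoxidation, in which hydroperoxide adds in conjugate fashion and the enolate closes onto the O–O bond, so the E-enone gives the trans epoxide (both centres set relative to each other by this closure) as a racemate because nothing differentiates the two faces.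

**Step 7**
Reactants: 10 racemic trans chalcone epoxide
Product: 11 2-[3-(benzyloxy)-5-bromo-4-methoxyphenyl]-3-oxo-3-[2,4,6-tris(benzyloxy)phenyl]propanal
Conditions: BF3·OEt2 (1.2 equiv), CH2Cl2, 0 °C, 30 min; cold aq. NaHCO3
Reagents that add atoms: none
Why: BF3 binds the oxirane oxygen and the C–O bond at the benzylic carbon (future C3) lengthens toward a cation stabilised by the para-methoxy group of ring B; the 2,4,6-tris(benzyloxy)benzoyl group then shifts from the neighbouring carbon to this centre, forming the C3–C4 bond, while the oxygen left on the old α-carbon collapses to the aldehyde that becomes C2. The closest known reaction type is the BF3-promoted Meinwald-type rearrangement of chalcone epoxides to α-formyl deoxybenzoins by 1,2-acyl migration. No ring is closed in this step. The new methine lies between two carbonyl groups, is enolisable and is obtained racemic, so no stereochemical control is needed and both epoxide centres are consumed. The step needs acyl migration in preference to hydride shift (which would give the 1,2-diketone), to fluoride capture (fluorohydrin) and to attack of an ortho oxygen on the benzylic centre (flavonol-type closure); this is secured by the benzylic cation sitting next to the acyl-bearing carbon, the electron-rich migrating aroyl group, benzyl protection of both ortho oxygens, and a short contact time at 0 °C in a non-nucleophilic solvent.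

**Step 8**
Reactants: 11 benzyl-protected keto aldehyde
Product: 14 3-(3-bromo-5-hydroxy-4-methoxyphenyl)-5,7-dihydroxy-4H-chromen-4-one, via debenzylated keto aldehyde 12 (not isolated), via 2-hydroxyisoflavanone hemiacetal 13 (not isolated)
Conditions: BCl3, C6HMe5, CH2Cl2, −78 to 0 °C; MeOH quench; HCl/MeOH, 50 °C
Reagents that add atoms: none
Why: Lewis-acid debenzylation followed by cyclodehydration, in which BCl3 ionises the four aryl benzyl ethers and pentamethylbenzene traps the benzyl cations by Friedel–Crafts alkylation, one ortho phenol of ring A adds to the aldehyde (6-exo-trig hemiacetal closure, either ortho phenol giving the same product because ring A is symmetric) and acid-promoted loss of water aromatises ring C, while the 4'-methyl ether, not chelated to a carbonyl, should survive at low temperature.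

**Step 9**
Reactants: 14 bromoisoflavone; 15 isoprene
Product: 16 5,7-dihydroxy-3-{3-hydroxy-4-methoxy-5-[(1E)-3-methylbuta-1,3-dien-1-yl]phenyl}-4H-chromen-4-one
Conditions: isoprene (excess), Pd(OAc)2 (5 mol%), P(o-tol)3, Et3N, DMF, 100 °C, sealed tube, BHT (trace)
Reagents that add atoms: isoprene, C=CC(C)=C
Why: Mizoroki–Heck reaction, in which zerovalent palladium formed in situ inserts into the C–Br bond, the aryl group adds to the unsubstituted vinyl terminus of isoprene (the methyl-bearing double bond is the more hindered) and syn β-hydride elimination gives the conjugated diene with the E styrenyl double bond.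

**Compound list**

1 | 5-bromovanillin (3-bromo-4-hydroxy-5-methoxybenzaldehyde) | COc1cc(C=O)cc(Br)c1O | starting material
2 | 3-bromo-4,5-dihydroxybenzaldehyde | O=Cc1cc(O)c(O)c(Br)c1 | intermediate
3 | iodomethane | CI | starting material
4 | 3-bromo-5-hydroxy-4-methoxybenzaldehyde | COc1c(O)cc(C=O)cc1Br | intermediate
5 | benzyl bromide | BrCc1ccccc1 | starting material
6 | 3-(benzyloxy)-5-bromo-4-methoxybenzaldehyde | COc1c(OCc2ccccc2)cc(C=O)cc1Br | intermediate
7 | 2,4,6-trihydroxyacetophenone | CC(=O)c1c(O)cc(O)cc1O | starting material
8 | 2,4,6-tris(benzyloxy)acetophenone | CC(=O)c1c(OCc2ccccc2)cc(OCc2ccccc2)cc1OCc1ccccc1 | intermediate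
9 | (E)-3-[3-(benzyloxy)-5-bromo-4-methoxyphenyl]-1-[2,4,6-tris(benzyloxy)phenyl]prop-2-en-1-one | O=C(/C=C/c1cc(Br)c(OC)c(OCc2ccccc2)c1)c1c(OCc2ccccc2)cc(OCc2ccccc2)cc1OCc1ccccc1 | intermediate
10 | racemic trans-[3-(3-benzyloxy-5-bromo-4-methoxyphenyl)oxiran-2-yl][2,4,6-tris(benzyloxy)phenyl]methanone, (2S*,3R*), one enantiomer drawn | O=C(c1c(OCc2ccccc2)cc(OCc2ccccc2)cc1OCc1ccccc1)[C@H]1O[C@@H]1c1cc(Br)c(OC)c(OCc2ccccc2)c1 | intermediate
11 | 2-[3-(benzyloxy)-5-bromo-4-methoxyphenyl]-3-oxo-3-[2,4,6-tris(benzyloxy)phenyl]propanal (racemic, labile centre undefined) | O=CC(c1cc(Br)c(OC)c(OCc2ccccc2)c1)C(=O)c1c(OCc2ccccc2)cc(OCc2ccccc2)cc1OCc1ccccc1 | intermediate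
12 | 2-(3-bromo-5-hydroxy-4-methoxyphenyl)-3-oxo-3-(2,4,6-trihydroxyphenyl)propanal (labile centre undefined) | O=CC(c1cc(O)c(OC)c(Br)c1)C(=O)c1c(O)cc(O)cc1O | intermediate (not isolated)
13 | 3-(3-bromo-5-hydroxy-4-methoxyphenyl)-2,5,7-trihydroxy-2,3-dihydro-4H-chromen-4-one (mixture of diastereomers, centres undefined) | OC1Oc2cc(O)cc(O)c2C(=O)C1c1cc(O)c(OC)c(Br)c1 | intermediate (not isolated)
14 | 3-(3-bromo-5-hydroxy-4-methoxyphenyl)-5,7-dihydroxy-4H-chromen-4-one | COc1c(O)cc(-c2coc3cc(O)cc(O)c3c2=O)cc1Br | intermediate
15 | isoprene | C=CC(C)=C | starting material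
16 | 5,7-dihydroxy-3-{3-hydroxy-4-methoxy-5-[(1E)-3-methylbuta-1,3-dien-1-yl]phenyl}-4H-chromen-4-one | C=C(C)/C=C/c1cc(-c2coc3cc(O)cc(O)c3c2=O)cc(O)c1OC | target

**Step count and risks**

Total step count: 9. Longest linear sequence: 8 steps (steps 1, 2, 3, 5, 6, 7, 8, 9, from 5-bromovanillin); step 4 lies on the shorter branch.

Steps most likely to fail:

1. Step 7 (acyl shift). The 4'-methoxy group is flanked by bromine and a benzyloxy group and may be twisted out of conjugation, so ionisation at the benzylic carbon could be slow. Fluoride capture of the opened epoxide, participation of an ortho benzyloxy oxygen with loss of benzyl, or deformylation of the β-keto aldehyde during work-up could then compete with the acyl shift. Fallback: set out from chalcone 9 and use an oxidative 1,2-aryl migration instead of the epoxide route. Tl(NO3)3·3H2O in MeOH/HC(OMe)3 should move ring B from Cβ to Cα and give the acetal 2-[3-(benzyloxy)-5-bromo-4-methoxyphenyl]-3,3-dimethoxy-1-[2,4,6-tris(benzyloxy)phenyl]propan-1-one F1, which has the same branched skeleton as 11 with the aldehyde masked. Carrying F1 through the conditions of step 8 (BCl3/C6HMe5, then HCl/MeOH) should unmask the aldehyde and the phenols and close ring C, so the route is rejoined at 14.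

2. Step 9 (Heck coupling). Oxidative addition into the electron-rich, ortho-substituted bromide may be slow; insertion may occur partly at the methyl-bearing terminus of isoprene; the π-allyl palladium intermediate may be intercepted by a phenoxide instead of eliminating; and isoprene or the product diene may polymerise or dimerise at 100 °C. Fallback: set out from 14 and form the same bond by Suzuki–Miyaura coupling, which fixes regiochemistry and E geometry in the reagent and avoids π-allyl intermediates. Hydroboration of 2-methylbut-1-en-3-yne with pinacolborane (Cp2Zr(H)Cl catalyst, then syn addition) should give (E)-4,4,5,5-tetramethyl-2-(3-methylbuta-1,3-dien-1-yl)-1,3,2-dioxaborolane F2. Coupling F2 with 14 (Pd(dppf)Cl2, K3PO4, dioxane/H2O, 80 °C) should give 16 directly.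

3. Step 8 (global debenzylation and ring closure). Benzyl cations may alkylate the phloroglucinol ring despite the scavenger, the 4'-methyl ether may be partly cleaved, and the unprotected β-keto aldehyde may lose its formyl group or stay bound as a boron chelate before ring C closes. Fallback: set out from 11 and separate ring closure from deprotection. MgBr2·OEt2 in toluene/Et2O at 60 °C should cleave one benzyl ether ortho to the ketone through a six-membered magnesium chelate; the freed phenol closes onto the aldehyde and catalytic TsOH completes dehydration to 5,7-bis(benzyloxy)-3-[3-(benzyloxy)-5-bromo-4-methoxyphenyl]-4H-chromen-4-one F3, a robust isoflavone that can be purified. Its three benzyl ethers are then removed without a Lewis acid by acidolysis in TFA with thioanisole as benzyl acceptor, returning to the route at 14.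

**Further compounds**

F1 | step 7 | 2-[3-(benzyloxy)-5-bromo-4-methoxyphenyl]-3,3-dimethoxy-1-[2,4,6-tris(benzyloxy)phenyl]propan-1-one (racemic) | COC(OC)C(c1cc(Br)c(OC)c(OCc2ccccc2)c1)C(=O)c1c(OCc2ccccc2)cc(OCc2ccccc2)cc1OCc1ccccc1
F2 | step 9 | (E)-4,4,5,5-tetramethyl-2-(3-methylbuta-1,3-dien-1-yl)-1,3,2-dioxaborolane | C=C(C)/C=C/B1OC(C)(C)C(C)(C)O1
F3 | step 8 | 5,7-bis(benzyloxy)-3-[3-(benzyloxy)-5-bromo-4-methoxyphenyl]-4H-chromen-4-one | COc1c(OCc2ccccc2)cc(-c2coc3cc(OCc4ccccc4)cc(OCc4ccccc4)c3c2=O)cc1Br
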